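A direct plan would first make both aromatic partners from simple phenols, then join the ring B aryloxyacetyl Evans imide A1 to 3,4,5-trimethoxybenzaldehyde A2 in a boron syn-aldol to adduct A3, cleave the auxiliary reductively to the 1,3-diol A4 and acetylate the primary hydroxyl of A4.
Its weakest points would be:
- the construction of the two arenes (ring halogenation/methoxylation, O-allylation and a para-Claisen rearrangement near 200 °C): many steps that would add nothing a catalogue does not offer;
- the auxiliary aldol: C7 and C8 would both depend on one C–C bond formation from a hindered aryloxyacetyl enolate, bought with a stoichiometric auxiliary that costs further steps to attach and to remove from a retro-aldol-prone β-hydroxy imide;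
- the final mono-acetylation of A4: it would rest only on a rate difference between two free hydroxyls, so diacetate formation and 1,3-acyl migration would be paid for with the most valuable material.

**Plan of the new route**
Numbering: C7 = carbinol carbon on ring A (3,4,5-trimethoxyphenyl), C8 = carbon bearing the ether oxygen to ring B (4-allyl-2,6-dimethoxyphenyl), C9 = CH2OAc.
Retrosynthetic cuts, in order: O9–acetyl and O7–silyl (end-game on a mono-ol), the two C9–H bonds (ester to alcohol), the C7–H bond (key step, which also fixes C8), the C8–O bond to ring B (SN2), the C8–Cl bond.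
No ring is formed at any stage: rings A and B are bought intact as a β-keto ester and a phenol, so no arene construction occurs.
Enabling feature: C8 lies between C7 and C9; with C7 as aryl ketone on ring A and C9 as ester, C8–H is doubly activated and C8 epimerises freely, so one catalytic hydride transfer to C7 can convert the racemate into the (7R,8R)-threo array.
Hence no auxiliary and no aldol are needed, and the acetate is put on a compound with a single free hydroxyl, so no diol is ever differentiated.

Key step: step 3

Remark on the chemistry: the (S,S)-ligand is assumed to deliver the 7R carbinol, by analogy with its sense of induction on simple aryl ketones; the (R,R)-complex would be used if the sense proved opposite.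

Step 1
Reactants: 1 ethyl 3-oxo-3-(3,4,5-trimethoxyphenyl)propanoate
Product: 2 ethyl 2-chloro-3-oxo-3-(3,4,5-trimethoxyphenyl)propanoate (racemic)
Conditions: SO2Cl2 (1.05 equiv), CH2Cl2, 0 °C → rt
Reagents that add atoms: sulfuryl chloride O=S(=O)(Cl)Cl
Why: Electrophilic α-chlorination of a β-keto ester through its enol, which should outpace attack on the acyl-deactivated ring A, with one equivalent of reagent limiting dichlorination; it is run before the allyl group and the electron-rich ring B are present.

Step 2
Reactants: 2 ethyl 2-chloro-3-oxo-3-(3,4,5-trimethoxyphenyl)propanoate; 3 4-allyl-2,6-dimethoxyphenol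
Product: 4 ethyl 2-(4-allyl-2,6-dimethoxyphenoxy)-3-oxo-3-(3,4,5-trimethoxyphenyl)propanoate (racemic)
Conditions: K2CO3 (1.5 equiv), acetone, rt → 50 °C; dilute acid work-up
Reagents that add atoms: none
Why: Williamson-type SN2 displacement of a chloride activated by two flanking carbonyl groups, in which the blocked ortho and para positions of the phenoxide leave O-alkylation as the only productive path; C8 is formed racemic and labile, which is what the next step requires.

Step 3
Reactants: 4 ethyl 2-(4-allyl-2,6-dimethoxyphenoxy)-3-oxo-3-(3,4,5-trimethoxyphenyl)propanoate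
Product: 6 ethyl (2S,3R)-2-(4-allyl-2,6-dimethoxyphenoxy)-3-hydroxy-3-(3,4,5-trimethoxyphenyl)propanoate, via enol tautomer 5 (not isolated)
Conditions: RuCl[(S,S)-TsDPEN](p-cymene) (1–2 mol %), HCO2H/Et3N (5:2), CH2Cl2, 30 °C
Reagents that add atoms: none
Why: This is a Noyori–Ikariya asymmetric transfer hydrogenation run as a dynamic kinetic resolution: the 18-electron hydride of divalent ruthenium generated from the precatalyst and formate passes Ru–H and N–H to the C7 carbonyl in a concerted outer-sphere six-membered transition state, while the two enantiomers of 4 interconvert through enol 5 because C8–H lies between the C7 ketone and the C9 ester. The closest known reaction type is the syn-selective transfer hydrogenation with dynamic kinetic resolution of α-alkoxy β-keto esters by the same catalyst family. No ring is closed. C7 is set by the catalyst, whose CH/π contact between the η6-p-cymene ligand and ring A should direct hydride to the Si face (7R), and C8 is set by selection between the equilibrating epimers, the faster one being that which keeps the C8–O bond anti to the incoming hydride (Felkin–Anh arrangement) and so gives the syn (2S,3R) ester, i.e. the threo (7R,8R) array of the target once C9 is reduced. The step needs racemisation to outrun reduction of the mismatched enantiomer, which the 1,3-dicarbonyl acidity of C8–H secures, and it needs the ketone to react in preference to the allyl group and the ester, which the coordinatively saturated hydride secures because it cannot bind an alkene.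

Step 4
Reactants: 6 ethyl (2S,3R)-2-(4-allyl-2,6-dimethoxyphenoxy)-3-hydroxy-3-(3,4,5-trimethoxyphenyl)propanoate
Product: 7 ethyl (2S,3R)-2-(4-allyl-2,6-dimethoxyphenoxy)-3-(triethylsilyloxy)-3-(3,4,5-trimethoxyphenyl)propanoate
Conditions: Et3SiOTf (1.3 equiv), 2,6-lutidine (2 equiv), CH2Cl2, −78 → 0 °C
Reagents that add atoms: triethylsilyl triflate CC[Si](CC)(CC)OS(=O)(=O)C(F)(F)F
Why: Silylation of the only hydroxyl group with a silyl triflate and a hindered base, which should cope with the crowded benzylic position and is too weakly basic to touch C8.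

Step 5
Reactants: 7 ethyl (2S,3R)-2-(4-allyl-2,6-dimethoxyphenoxy)-3-(triethylsilyloxy)-3-(3,4,5-trimethoxyphenyl)propanoate
Product: 8 (2R,3R)-2-(4-allyl-2,6-dimethoxyphenoxy)-3-(triethylsilyloxy)-3-(3,4,5-trimethoxyphenyl)propan-1-ol
Conditions: i-Bu2AlH (2.5 equiv), CH2Cl2, −78 → −20 °C; aqueous potassium sodium tartrate
Reagents that add atoms: none
Why: Hydride reduction of the ester to the primary alcohol at low temperature, where the terminal alkene is not hydroaluminated and the aluminium alkoxide is too weakly basic to move the silyl group; C8 changes only its descriptor from S to R because C9 drops in CIP priority.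

Step 6
Reactants: 8 (2R,3R)-2-(4-allyl-2,6-dimethoxyphenoxy)-3-(triethylsilyloxy)-3-(3,4,5-trimethoxyphenyl)propan-1-ol
Product: 9 (2R,3R)-2-(4-allyl-2,6-dimethoxyphenoxy)-3-(triethylsilyloxy)-3-(3,4,5-trimethoxyphenyl)propyl acetate
Conditions: Ac2O (1.5 equiv), pyridine (3 equiv), DMAP (5 mol %), CH2Cl2, 0 °C → rt
Reagents that add atoms: acetic anhydride CC(=O)OC(C)=O
Why: DMAP-catalysed acetylation of the single free hydroxyl, so that no site selectivity is asked of the reagent.

Step 7
Reactants: 9 (2R,3R)-2-(4-allyl-2,6-dimethoxyphenoxy)-3-(triethylsilyloxy)-3-(3,4,5-trimethoxyphenyl)propyl acetate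
Product: 10 (2R,3R)-2-(4-allyl-2,6-dimethoxyphenoxy)-3-hydroxy-3-(3,4,5-trimethoxyphenyl)propyl acetate (target)
Conditions: HF·pyridine, pyridine, THF, 0 °C → rt
Reagents that add atoms: none
Why: Fluoride cleavage of the Si–O bond under buffered, weakly acidic conditions, in which the acetate should neither hydrolyse nor migrate from O9 to O7 and the benzylic C7–O bond should not ionise.

**Compound list**
1 | ethyl 3-oxo-3-(3,4,5-trimethoxyphenyl)propanoate (ethyl 3,4,5-trimethoxybenzoylacetate) | CCOC(=O)CC(=O)c1cc(OC)c(OC)c(OC)c1 | starting material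
2 | ethyl 2-chloro-3-oxo-3-(3,4,5-trimethoxyphenyl)propanoate (racemic) | CCOC(=O)C(Cl)C(=O)c1cc(OC)c(OC)c(OC)c1 | intermediate
3 | 4-allyl-2,6-dimethoxyphenol (methoxyeugenol) | C=CCc1cc(OC)c(O)c(OC)c1 | starting material
4 | ethyl 2-(4-allyl-2,6-dimethoxyphenoxy)-3-oxo-3-(3,4,5-trimethoxyphenyl)propanoate (racemic) | CCOC(=O)C(Oc1c(OC)cc(CC=C)cc1OC)C(=O)c1cc(OC)c(OC)c(OC)c1 | intermediate
5 | ethyl (E)-2-(4-allyl-2,6-dimethoxyphenoxy)-3-hydroxy-3-(3,4,5-trimethoxyphenyl)prop-2-enoate (chelated enol of 4) | CCOC(=O)/C(Oc1c(OC)cc(CC=C)cc1OC)=C(\O)c1cc(OC)c(OC)c(OC)c1 | intermediate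
6 | ethyl (2S,3R)-2-(4-allyl-2,6-dimethoxyphenoxy)-3-hydroxy-3-(3,4,5-trimethoxyphenyl)propanoate | CCOC(=O)[C@@H](Oc1c(OC)cc(CC=C)cc1OC)[C@H](O)c1cc(OC)c(OC)c(OC)c1 | intermediate
7 | ethyl (2S,3R)-2-(4-allyl-2,6-dimethoxyphenoxy)-3-(triethylsilyloxy)-3-(3,4,5-trimethoxyphenyl)propanoate | CCOC(=O)[C@@H](Oc1c(OC)cc(CC=C)cc1OC)[C@H](O[Si](CC)(CC)CC)c1cc(OC)c(OC)c(OC)c1 | intermediate
8 | (2R,3R)-2-(4-allyl-2,6-dimethoxyphenoxy)-3-(triethylsilyloxy)-3-(3,4,5-trimethoxyphenyl)propan-1-ol | C=CCc1cc(OC)c(O[C@H](CO)[C@H](O[Si](CC)(CC)CC)c2cc(OC)c(OC)c(OC)c2)c(OC)c1 | intermediate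
9 | (2R,3R)-2-(4-allyl-2,6-dimethoxyphenoxy)-3-(triethylsilyloxy)-3-(3,4,5-trimethoxyphenyl)propyl acetate | C=CCc1cc(OC)c(O[C@H](COC(C)=O)[C@H](O[Si](CC)(CC)CC)c2cc(OC)c(OC)c(OC)c2)c(OC)c1 | intermediate
10 | (2R,3R)-2-(4-allyl-2,6-dimethoxyphenoxy)-3-hydroxy-3-(3,4,5-trimethoxyphenyl)propyl acetate | C=CCc1cc(OC)c(O[C@H](COC(C)=O)[C@H](O)c2cc(OC)c(OC)c(OC)c2)c(OC)c1 | target

**Step count and risks**
Total step count: 7. Longest linear sequence: 7 steps (1 to 10); phenol 3 enters at step 2.

Steps most likely to fail:

1. Step 3. Racemisation at C8 might not keep pace with reduction, or the bulky di-ortho-substituted aryloxy group might erode the syn preference or slow hydride transfer. The fallback sets out from 3 and returns at 8. Phenol 3 would be O-alkylated (K2CO3, acetone) with (S)-3-(2-bromoacetyl)-4-isopropyloxazolidin-2-one F1, itself obtained from the lithiated commercial oxazolidinone and bromoacetyl bromide, to give imide A1. Enolisation with Bu2BOTf/Et3N and Evans syn-aldol addition to aldehyde A2 would give adduct A3, whose hydroxyl would be silylated (Et3SiOTf, 2,6-lutidine) to the C7 triethylsilyl ether F2. Reductive removal of the auxiliary with LiBH4/MeOH in THF at 0 °C would then deliver 8, still without passing through a diol.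

2. Step 2. The hindered phenoxide might act as a base on the acidic chloride or attack chlorine instead of carbon, so that substitution stalls. The fallback sets out from 3 and returns at 4. Phenol 3 would be alkylated with ethyl bromoacetate (K2CO3, acetone) to ethyl 2-(4-allyl-2,6-dimethoxyphenoxy)acetate F3. Its lithium enolate (LiN(SiMe3)2, 2.1 equiv, THF, −78 °C) would be C-acylated with 3,4,5-trimethoxybenzoyl chloride in a crossed Claisen condensation to give 4. This moves the hindered oxygen nucleophile onto an unhindered, non-acidic primary bromide and makes steps 1 and 2 unnecessary.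

3. Step 7. During desilylation the acetyl group might migrate from O9 to O7, or the ring A benzylic C7–O bond might ionise. The fallback sets out from 6 and returns at 10. Ester 6 would be reduced with LiBH4 (THF, 0 °C) to diol A4. An immobilised lipase (Candida antarctica lipase B, a serine hydrolase) with vinyl acetate in MTBE at 30 °C would then transfer acetyl to the primary hydroxyl alone to give 10. No silyl group and no acidic or basic deprotection would be involved, and steps 4 to 7 would be replaced.

**Further compounds**
F1 | step 3 | (S)-3-(2-bromoacetyl)-4-isopropyloxazolidin-2-one | CC(C)[C@H]1COC(=O)N1C(=O)CBr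
F2 | step 3 | (S)-3-[(2S,3R)-2-(4-allyl-2,6-dimethoxyphenoxy)-3-(triethylsilyloxy)-3-(3,4,5-trimethoxyphenyl)propanoyl]-4-isopropyloxazolidin-2-one | CC(C)[C@H]1COC(=O)N1C(=O)[C@@H](Oc1c(OC)cc(CC=C)cc1OC)[C@H](O[Si](CC)(CC)CC)c1cc(OC)c(OC)c(OC)c1
F3 | step 2 | ethyl 2-(4-allyl-2,6-dimethoxyphenoxy)acetate | CCOC(=O)COc1c(OC)cc(CC=C)cc1OC
F0 | step 7 | none | none
A1 | direct plan | (S)-3-[2-(4-allyl-2,6-dimethoxyphenoxy)acetyl]-4-isopropyloxazolidin-2-one | CC(C)[C@H]1COC(=O)N1C(=O)COc1c(OC)cc(CC=C)cc1OC
A2 | direct plan | 3,4,5-trimethoxybenzaldehyde | COc1cc(C=O)cc(OC)c1OC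
A3 | direct plan | (S)-3-[(2S,3R)-2-(4-allyl-2,6-dimethoxyphenoxy)-3-hydroxy-3-(3,4,5-trimethoxyphenyl)propanoyl]-4-isopropyloxazolidin-2-one | CC(C)[C@H]1COC(=O)N1C(=O)[C@@H](Oc1c(OC)cc(CC=C)cc1OC)[C@H](O)c1cc(OC)c(OC)c(OC)c1
A4 | direct plan | (1R,2R)-2-(4-allyl-2,6-dimethoxyphenoxy)-1-(3,4,5-trimethoxyphenyl)propane-1,3-diol | C=CCc1cc(OC)c(O[C@H](CO)[C@H](O)c2cc(OC)c(OC)c(OC)c2)c(OC)c1
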